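All runs were generated by integration from invented constants; noise was put on by code.

The starting material is the account here, taken as the limiting reagent. Every entry below is a share of its charge, and the ledger counts the share missing from the target.

| flask | starting material | protic impurity | remark | time |
|---|---|---|---|---|
| summer | 5.7 mM (in portions, 2) | 6 mM | run made earlier; portions every 3.0 h |  |
| autumn | 9.2 mM (in portions, 2) | 6 mM | run made earlier; portions every 3.0 h |  |
| midnight | 14 mM (in portions, 2) | 6 mM | run made earlier; portions every 3.0 h |  |
| Tuesday's | 20 mM (in portions, 2) | 6.00 mM | the portions of starting material follow each other after 3.0 h, the first at the start | 20 h |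
| Monday's | 5.0 mM | 6.00 mM | everything together at the start | 20 h |

- summer (time / h: target / %): 2.00: 47.2; 5.00: 94.9; 10.0: 94.6; 15.0: 96.5; 20.0: 95.2
- autumn (time / h: target / %): 4.00: 91.5; 8.00: 93.1; 12.0: 93.7; 15.0: 93.1; 20.0: 93.6
- midnight (time / h: target / %): 2.00: 46.6; 5.00: 88.9; 10.0: 90.5; 15.0: 90.5; 20.0: 91.1

(readings scatter by 0.5 percentage points)



* which of the two ends with the higher amount of target, in percent of the starting material charged ("neither" if they lie within 2 percentage points) (Tuesday's / Monday's / neither)
* target at the end, in percent of the starting material charged, Tuesday's
* target at the end, in percent of the starting material charged, Monday's

The target readings stop moving once the last portion has reacted, so each plateau closes the books of its run. The last 3 readings leave 4.57% missing in the summer run, with portions of 2.85 mM, and 9.30% in the midnight run, with portions of 7.00 mM. The difference divided by the difference in portion size gives 0.0114 mM⁻¹ of the charge, the loss per millimolar of portion. The autumn run was not used for this line, and it reads 6.53% missing where the line puts 6.56%.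

The ledger also shows when this entry is booked. At 2.00 h, before the second portion, the summer and midnight target readings differ by 0.6 percentage points, beside a scatter of 0.5 points on each reading. That gap is less than the 4.7 points between their end losses, so in these two runs the hours to watch are those after the second portion.

Tuesday's portions of 10.0 mM lie beyond the tested range, and the line extended there books 12.7% missing, which leaves 87.3% target. Monday's single shot has no earlier portion, so the line does not apply to it. The nearest entry is the first-portion shortfall at 2.00 h, which is 5.60% of that portion in the summer run and 6.80% in the midnight run. This reckoning puts Monday's near 93.8% or a little above, as those shortfalls are scattered readings that may still hold unreacted starting material, and that is higher than Tuesday's by more than the margin.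

The forecast gave 87.5% for Tuesday's and 93.2% for Monday's, with Monday's ahead, holding that “the portion size sets the loss”.

The simulation gives 86.5% for Tuesday's and 95.5% for Monday's, so Monday's ends higher.

    starting material → target, rate k1*[starting material]/(1 + ([starting material]/sat1)) (7.31 mM, k = 0.00154 s⁻¹)
    starting material + target → side product (k = 0.00693 L mol⁻¹ s⁻¹)
    starting material + protic impurity → quenched substrate (k = 0.00404 L mol⁻¹ s⁻¹)
    starting material ⇌ dormant form (K = 0.407, k = 5.50 × 10⁻⁵ s⁻¹)

In Tuesday's flask the side product stood at 2.73% at 3.00 h, just before the last addition, and at 11.1% by 10.0 h. Half of the turnover to side product came by 3.15 h, later than half of the turnover to target at 1.80 h. Tuesday's missing share is 13.5%, against 12.7% from the loss per millimolar of portion. For the same flask with 8.0 mM of starting material, that loss reckons 94.1% target, and the flask ended at 94.1%.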